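In ring A the oxygen-bearing carbons C5, C7 and C8a alternate with C4a (which carries the C4 carbonyl), C6 and C8 (which carries the chiral chain). Such a ring is a cyclised poly-β-carbonyl chain, and the route opens it at C4a–C5. One Mg(OMe)2-induced Claisen closure turns an open methyl 4-alkyl-3,5,7-trioxooctanoate into the 3-alkylphloroacetophenone. The precursor already holds the three ring oxygens and the acetyl unit (future C4 and C3). On its C4 it carries the limonene-derived side chain, with the tertiary alcohol as its TES ether. It is grown from both methyl groups of a symmetrical 3-alkylacetylacetone. Allyl ethers guard the phenols, so the flavone is finished without strong acid.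

Key step: step 9

Assumption: commercial (+)-limonene oxide (cis/trans mixture made from (R)-limonene) is taken as enantiopure at C4; ring atoms carry flavone numbers and the chains of 13 and 15 are numbered from the ester carbon (C1).

Step 1
Reactants: 1 (4R)-limonene 1,2-oxide
Product: 3 (3R)-6-oxo-3-(prop-1-en-2-yl)heptanal, via limonene-1,2-diol 2 (not isolated)
Conditions: H5IO6 (1.2 equiv), THF–H2O, 0 °C to rt
Reagents that add atoms: water, O
Why: Acid-catalysed hydrolysis of either epoxide isomer gives the 1,2-diol, which periodic acid cleaves (Malaprade glycol cleavage) without touching the isopropenyl group or the C4 stereocentre, the source of the only stereocentre of the target.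

Step 2
Reactants: 3 (3R)-6-oxo-3-(prop-1-en-2-yl)heptanal
Product: 4 (3R)-6-oxo-3-(prop-1-en-2-yl)heptanoic acid
Conditions: NaClO2, NaH2PO4, 2-methyl-2-butene, t-BuOH–H2O, rt
Reagents that add atoms: sodium chlorite, [Na+].[O-]Cl=O
Why: The Pinnick oxidation is selective for the aldehyde, and 2-methyl-2-butene traps the hypochlorous acid that could otherwise attack the isopropenyl group.

Step 3
Reactants: 4 (3R)-6-oxo-3-(prop-1-en-2-yl)heptanoic acid
Product: 5 (3R)-6-hydroxy-6-methyl-3-(prop-1-en-2-yl)heptanoic acid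
Conditions: MeMgCl (3 equiv), THF, −40 to 0 °C; then cold 1 M HCl to pH 4
Reagents that add atoms: methylmagnesium chloride, C[Mg]Cl
Why: In this Grignard addition the first equivalent makes an inert magnesium carboxylate and the next adds to the methyl ketone, which gives the gem-dimethyl carbinol and no new stereocentre.

Step 4
Reactants: 5 (3R)-6-hydroxy-6-methyl-3-(prop-1-en-2-yl)heptanoic acid
Product: 7 (3R)-6-methyl-3-(prop-1-en-2-yl)-6-(triethylsilyloxy)heptanoic acid, via bis-silylated ester 6 (not isolated)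
Conditions: TESOTf (2.3 equiv), 2,6-lutidine, CH2Cl2, 0 °C; then H2O–THF, rt
Reagents that add atoms: triethylsilyl trifluoromethanesulfonate, CC[Si](CC)(CC)OS(=O)(=O)C(F)(F)F
Why: Silyl triflate silylation reaches the hindered tertiary alcohol, the labile silyl ester hydrolyses on contact with water, and the ether later prevents the alkoxide from closing a tetrahydropyran onto the primary iodide.

Step 5
Reactants: 7 (3R)-6-methyl-3-(prop-1-en-2-yl)-6-(triethylsilyloxy)heptanoic acid
Product: 9 triethyl{[(5S)-5-(iodomethyl)-2,6-dimethylhept-6-en-2-yl]oxy}silane, via Barton ester 8 (not isolated)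
Conditions: 1-hydroxypyridine-2(1H)-thione, DCC, CH2Cl2, 0 °C, dark; then CHI3 (2 equiv), tungsten lamp, 15 °C
Reagents that add atoms: iodoform, IC(I)I; 1-hydroxypyridine-2(1H)-thione, On1ccccc1=S (its atoms only in 8)
Why: The Barton decarboxylative iodination excises the surplus carbon without electrophilic iodine, which would iodolactonise this pent-4-enoic acid, and iodine transfer from CHI3 should outrun the 1,2-vinyl shift of the homoallyl radical, so the neighbouring stereocentre keeps its spatial arrangement (only the descriptor changes).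

Step 6
Reactants: 9 triethyl{[(5S)-5-(iodomethyl)-2,6-dimethylhept-6-en-2-yl]oxy}silane; 10 acetylacetone
Product: 11 3-[(2R)-5-methyl-2-(prop-1-en-2-yl)-5-(triethylsilyloxy)hexyl]pentane-2,4-dione
Conditions: 10 (4 equiv), K2CO3, acetone, reflux
Reagents that add atoms: none
Why: SN2 C-alkylation of a soft, weakly basic β-diketone enolate by a soft iodide avoids the E2 loss of the allylic β-hydrogen that harder bases would provoke, and the excess of 10 suppresses dialkylation.

Step 7
Reactants: 11 3-[(2R)-5-methyl-2-(prop-1-en-2-yl)-5-(triethylsilyloxy)hexyl]pentane-2,4-dione; 12 dimethyl carbonate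
Product: 13 methyl 4-[(2R)-5-methyl-2-(prop-1-en-2-yl)-5-(triethylsilyloxy)hexyl]-3,5-dioxohexanoate
Conditions: LiN(iPr)2 (3.3 equiv), THF, −78 to 0 °C; 12, −78 to −10 °C; AcOH quench
Reagents that add atoms: none
Why: In this γ-acylation of a 1,3-diketone dianion (Claisen-type carbomethoxylation) the terminal carbanion is the most nucleophilic site, the third equivalent of base absorbs the more acidic product, and the symmetry of 11 makes both methyl groups equivalent.

Step 8
Reactants: 13 methyl 4-[(2R)-5-methyl-2-(prop-1-en-2-yl)-5-(triethylsilyloxy)hexyl]-3,5-dioxohexanoate; 14 N-methoxy-N-methylacetamide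
Product: 15 methyl 4-[(2R)-5-methyl-2-(prop-1-en-2-yl)-5-(triethylsilyloxy)hexyl]-3,5,7-trioxooctanoate
Conditions: LiN(iPr)2 (3.3 equiv), THF, −78 to 0 °C; 14 (1.2 equiv), −78 to −20 °C; AcOH quench at −78 °C
Reagents that add atoms: none
Why: In this terminal acylation of a fully metalated 3,5-dioxo ester (polyanion Claisen acylation with a Weinreb amide) the last-formed C6 carbanion is the most reactive site, and the chelated tetrahedral adduct releases the C7 ketone only on the cold quench, which prevents over-addition and premature ring closure.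

Step 9
Reactants: 15 methyl 4-[(2R)-5-methyl-2-(prop-1-en-2-yl)-5-(triethylsilyloxy)hexyl]-3,5,7-trioxooctanoate
Product: 16 1-{2,4,6-trihydroxy-3-[(2R)-5-methyl-2-(prop-1-en-2-yl)-5-(triethylsilyloxy)hexyl]phenyl}ethanone
Conditions: Mg(OMe)2 (5 equiv), MeOH, reflux, argon; then cold 1 M HCl to pH 4
Reagents that add atoms: none
Why: Proposed new method: Mg(OMe)2 turns the most acidic unit, the C5/C7 diketone, into its chelated enolate, whose carbon C6 adds to the magnesium-activated ester carbonyl C1; loss of methoxide and enolisation give the aromatic ring, an irreversible sink that also drains the reversibly formed 2-pyranone. The closest known reaction type is the base- or Mg(OMe)2-induced Claisen cyclisation of unbranched 3,5,7-trioxoalkanoates and of the derived 6-acetonyl-4-hydroxy-2-pyranones to acylphloroglucinols, and a branch at C4 has not been tested. Ring A closes in a 6-(enolendo)-exo-trig mode. No stereocentre is created, both C4 epimers converge on the planar C8, and the side-chain stereocentre lies away from every acidic position. The selectivity needed is Claisen folding (C6 onto C1) over aldol folding (C2 onto C7, leading to an orsellinate): the alkyl group disfavours every C4-centred enolate, including the C2/C4 dianion that would leave C7 as a free ketone, so C7 stays masked in the C5–C7 chelate while the less acidic keto ester end remains largely protonated and electrophilic. Hydroxide-free methoxide matched to the methyl ester excludes saponification, which would close the Claisen channel, and the tertiary TES ether tolerates it.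

Step 10
Reactants: 16 1-{2,4,6-trihydroxy-3-[(2R)-5-methyl-2-(prop-1-en-2-yl)-5-(triethylsilyloxy)hexyl]phenyl}ethanone
Product: 17 1-{4,6-bis(allyloxy)-2-hydroxy-3-[(2R)-5-methyl-2-(prop-1-en-2-yl)-5-(triethylsilyloxy)hexyl]phenyl}ethanone
Conditions: allyl bromide (2.1 equiv), K2CO3, acetone, reflux, argon
Reagents that add atoms: allyl bromide, C=CCBr
Why: In this Williamson etherification the future C7 and C5 hydroxyls react, while the hydroxyl wedged between the acetyl group and the branched alkyl group and chelated to the carbonyl (future C8a–OH) stays free, which later fixes the 8-alkyl rather than the 6-alkyl flavone.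

Step 11
Reactants: 18 methyl 2,4-dihydroxybenzoate
Product: 19 methyl 2,4-bis(allyloxy)benzoate
Conditions: allyl bromide (2.5 equiv), K2CO3, DMF, 60 °C
Reagents that add atoms: allyl bromide, C=CCBr
Why: Williamson etherification protects both phenols as allyl ethers, which survive acid chloride formation where acetal protecting groups would not.

Step 12
Reactants: 19 methyl 2,4-bis(allyloxy)benzoate
Product: 20 2,4-bis(allyloxy)benzoic acid
Conditions: NaOH, MeOH–H2O, 60 °C; then HCl to pH 3
Reagents that add atoms: sodium hydroxide, [Na+].[OH-]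
Why: Saponification cleaves the methyl ester, and aryl allyl ethers are inert to hydroxide.

Step 13
Reactants: 17 1-{4,6-bis(allyloxy)-2-hydroxy-3-[(2R)-5-methyl-2-(prop-1-en-2-yl)-5-(triethylsilyloxy)hexyl]phenyl}ethanone; 20 2,4-bis(allyloxy)benzoic acid
Product: 22 1-{4,6-bis(allyloxy)-2-hydroxy-3-[(2R)-5-methyl-2-(prop-1-en-2-yl)-5-(triethylsilyloxy)hexyl]phenyl}-3-[2,4-bis(allyloxy)phenyl]propane-1,3-dione, via aroyl chloride 21 (not isolated)
Conditions: 20, (COCl)2, cat. DMF, CH2Cl2, rt, evaporate; 17, LiN(SiMe3)2 (3.2 equiv), THF, −78 °C, add 21 (1.0 equiv), −78 °C to rt; AcOH quench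
Reagents that add atoms: oxalyl chloride, O=C(Cl)C(=O)Cl (its chlorine only in 21)
Why: This is a Claisen-type C-aroylation of the lithium phenoxide–enolate dianion of an o-hydroxyacetophenone, and any O-aroylated material is carried to the same 1,3-diketone by Baker–Venkataraman rearrangement under the excess base.

Step 14
Reactants: 22 1-{4,6-bis(allyloxy)-2-hydroxy-3-[(2R)-5-methyl-2-(prop-1-en-2-yl)-5-(triethylsilyloxy)hexyl]phenyl}-3-[2,4-bis(allyloxy)phenyl]propane-1,3-dione
Product: 24 5,7-bis(allyloxy)-2-[2,4-bis(allyloxy)phenyl]-8-[(2R)-5-hydroxy-5-methyl-2-(prop-1-en-2-yl)hexyl]-4H-chromen-4-one, via TES-protected flavone 23 (not isolated)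
Conditions: HCl (0.1 M) in THF–H2O (4:1), 40 °C
Reagents that add atoms: none
Why: Acid-catalysed cyclodehydration of the o-hydroxyaryl 1,3-diketone runs through the only free phenol (C8a–OH), and the same dilute aqueous acid hydrolyses the TES ether, while it is too mild to protonate the isopropenyl group or ionise the tertiary alcohol and the allylated C7 oxygen cannot close a chroman.

Step 15
Reactants: 24 5,7-bis(allyloxy)-2-[2,4-bis(allyloxy)phenyl]-8-[(2R)-5-hydroxy-5-methyl-2-(prop-1-en-2-yl)hexyl]-4H-chromen-4-one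
Product: 25 2-(2,4-dihydroxyphenyl)-5,7-dihydroxy-8-[(2R)-5-hydroxy-5-methyl-2-(prop-1-en-2-yl)hexyl]-4H-chromen-4-one (CNP0318654.1)
Conditions: Pd(PPh3)4 (10 mol %), morpholine (12 equiv), THF, 40 °C, argon
Reagents that add atoms: none
Why: In this Tsuji–Trost deallylation zerovalent palladium ionises the four aryl allyl ethers and excess morpholine captures the allyl units, under near-neutral conditions that leave the isopropenyl group, the tertiary alcohol and the stereocentre untouched.

Compound list
1 | (4R)-limonene 1,2-oxide, (4R)-1-methyl-4-(prop-1-en-2-yl)-7-oxabicyclo[4.1.0]heptane, cis/trans mixture | C=C(C)[C@@H]1CCC2(C)OC2C1 | starting material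
2 | (4R)-1-methyl-4-(prop-1-en-2-yl)cyclohexane-1,2-diol | C=C(C)[C@@H]1CCC(C)(O)C(O)C1 | intermediate
3 | (3R)-6-oxo-3-(prop-1-en-2-yl)heptanal | C=C(C)[C@H](CCC(C)=O)CC=O | intermediate
4 | (3R)-6-oxo-3-(prop-1-en-2-yl)heptanoic acid | C=C(C)[C@H](CCC(C)=O)CC(=O)O | intermediate
5 | (3R)-6-hydroxy-6-methyl-3-(prop-1-en-2-yl)heptanoic acid | C=C(C)[C@H](CCC(C)(C)O)CC(=O)O | intermediate
6 | triethylsilyl (3R)-6-methyl-3-(prop-1-en-2-yl)-6-(triethylsilyloxy)heptanoate | C=C(C)[C@H](CCC(C)(C)O[Si](CC)(CC)CC)CC(=O)O[Si](CC)(CC)CC | intermediate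
7 | (3R)-6-methyl-3-(prop-1-en-2-yl)-6-(triethylsilyloxy)heptanoic acid | C=C(C)[C@H](CCC(C)(C)O[Si](CC)(CC)CC)CC(=O)O | intermediate
8 | 2-thioxopyridin-1(2H)-yl (3R)-6-methyl-3-(prop-1-en-2-yl)-6-(triethylsilyloxy)heptanoate | C=C(C)[C@H](CCC(C)(C)O[Si](CC)(CC)CC)CC(=O)On1ccccc1=S | intermediate
9 | triethyl{[(5S)-5-(iodomethyl)-2,6-dimethylhept-6-en-2-yl]oxy}silane | C=C(C)[C@H](CCC(C)(C)O[Si](CC)(CC)CC)CI | intermediate
10 | acetylacetone | CC(=O)CC(C)=O | starting material
11 | 3-[(2R)-5-methyl-2-(prop-1-en-2-yl)-5-(triethylsilyloxy)hexyl]pentane-2,4-dione | C=C(C)[C@H](CCC(C)(C)O[Si](CC)(CC)CC)CC(C(C)=O)C(C)=O | intermediate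
12 | dimethyl carbonate | COC(=O)OC | starting material
13 | methyl 4-[(2R)-5-methyl-2-(prop-1-en-2-yl)-5-(triethylsilyloxy)hexyl]-3,5-dioxohexanoate (C4 epimers, keto–enol mixture) | C=C(C)[C@H](CCC(C)(C)O[Si](CC)(CC)CC)CC(C(C)=O)C(=O)CC(=O)OC | intermediate
14 | N-methoxy-N-methylacetamide | CON(C)C(C)=O | starting material
15 | methyl 4-[(2R)-5-methyl-2-(prop-1-en-2-yl)-5-(triethylsilyloxy)hexyl]-3,5,7-trioxooctanoate (C4 epimers, keto–enol mixture) | C=C(C)[C@H](CCC(C)(C)O[Si](CC)(CC)CC)CC(C(=O)CC(=O)OC)C(=O)CC(C)=O | intermediate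
16 | 1-{2,4,6-trihydroxy-3-[(2R)-5-methyl-2-(prop-1-en-2-yl)-5-(triethylsilyloxy)hexyl]phenyl}ethanone | C=C(C)[C@H](CCC(C)(C)O[Si](CC)(CC)CC)Cc1c(O)cc(O)c(C(C)=O)c1O | intermediate
17 | 1-{4,6-bis(allyloxy)-2-hydroxy-3-[(2R)-5-methyl-2-(prop-1-en-2-yl)-5-(triethylsilyloxy)hexyl]phenyl}ethanone | C=C(C)[C@H](CCC(C)(C)O[Si](CC)(CC)CC)Cc1c(OCC=C)cc(OCC=C)c(C(C)=O)c1O | intermediate
18 | methyl 2,4-dihydroxybenzoate | COC(=O)c1ccc(O)cc1O | starting material
19 | methyl 2,4-bis(allyloxy)benzoate | C=CCOc1ccc(C(=O)OC)c(OCC=C)c1 | intermediate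
20 | 2,4-bis(allyloxy)benzoic acid | C=CCOc1ccc(C(=O)O)c(OCC=C)c1 | intermediate
21 | 2,4-bis(allyloxy)benzoyl chloride | C=CCOc1ccc(C(=O)Cl)c(OCC=C)c1 | intermediate
22 | 1-{4,6-bis(allyloxy)-2-hydroxy-3-[(2R)-5-methyl-2-(prop-1-en-2-yl)-5-(triethylsilyloxy)hexyl]phenyl}-3-[2,4-bis(allyloxy)phenyl]propane-1,3-dione | C=C(C)[C@H](CCC(C)(C)O[Si](CC)(CC)CC)Cc1c(OCC=C)cc(OCC=C)c(C(=O)CC(=O)c2ccc(OCC=C)cc2OCC=C)c1O | intermediate
23 | 5,7-bis(allyloxy)-2-[2,4-bis(allyloxy)phenyl]-8-[(2R)-5-methyl-2-(prop-1-en-2-yl)-5-(triethylsilyloxy)hexyl]-4H-chromen-4-one | C=C(C)[C@H](CCC(C)(C)O[Si](CC)(CC)CC)Cc1c(OCC=C)cc(OCC=C)c2c(=O)cc(-c3ccc(OCC=C)cc3OCC=C)oc12 | intermediate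
24 | 5,7-bis(allyloxy)-2-[2,4-bis(allyloxy)phenyl]-8-[(2R)-5-hydroxy-5-methyl-2-(prop-1-en-2-yl)hexyl]-4H-chromen-4-one | C=C(C)[C@H](CCC(C)(C)O)Cc1c(OCC=C)cc(OCC=C)c2c(=O)cc(-c3ccc(OCC=C)cc3OCC=C)oc12 | intermediate
25 | 2-(2,4-dihydroxyphenyl)-5,7-dihydroxy-8-[(2R)-5-hydroxy-5-methyl-2-(prop-1-en-2-yl)hexyl]-4H-chromen-4-one | C=C(C)[C@H](CCC(C)(C)O)Cc1c(O)cc(O)c2c(=O)cc(-c3ccc(O)cc3O)oc12 | target

Total step count: 15. Longest linear sequence: 13 steps (steps 1–10, 13, 14 and 15); steps 11 and 12 form the ring B branch.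

Steps most likely to fail

1. Step 9 (bears the label).
- What may go wrong: methoxide may cleave the poorly enolised C3–C4–C5 diketone by retro-Claisen attack before C6 reaches C1, or the chain may fold in the aldol sense.
- The fallback uses known chemistry only. It sets out from 9 and comes back at 16.
- Commercial 2,4,6-trihydroxyacetophenone is mono-iodinated with N-iodosuccinimide (its two free ring positions are equivalent) to 3-iodo-2,4,6-trihydroxyacetophenone F1.
- F1 is peracetylated (Ac2O, pyridine) to 3-iodo-2,4,6-triacetoxyacetophenone F2.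
- Zinc insertion into 9 (Zn dust, LiCl, THF) gives the side-chain alkylzinc iodide F3.
- Negishi coupling of F3 with F2 (Pd(OAc)2, SPhos, THF) gives the 3-alkyl-2,4,6-triacetoxyacetophenone F4.
- K2CO3 in MeOH removes the acetates without touching the TES ether and delivers 16.

2. Step 8.
- What may go wrong: metalation of the branched tricarbonyl may stay incomplete, so that proton transfer from 14 or from residual C4–H quenches the C6 carbanion. The product may also cyclise during work-up.
- The fallback sets out from 13 and comes back at 15. It masks two acidic sites in a ring.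
- DBU in hot toluene lactonises 13 to the 5-alkyl-4-hydroxy-6-methyl-2-pyranone F5.
- The dianion of F5 (LiN(iPr)2, 2.2 equiv, THF, −78 °C) is acylated on the 6-methyl group by 14 to give the 6-(2-oxopropyl)-2-pyranone F6.
- Mg(OMe)2 in MeOH opens the lactone of F6 by methanolysis to 15 in the flask, where the conditions of step 9 carry it on.

3. Step 6.
- What may go wrong: substitution at the β-branched carbon is slow, which gives O-alkylation and loss of HI time to compete.
- The fallback sets out from 9 and comes back at 13. It changes the nucleophile and the order of bond formation.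
- The far more nucleophilic dianion of commercial methyl acetoacetate (LiN(iPr)2, 2.1 equiv, THF, 0 °C) is alkylated at its γ-carbon by 9. This gives methyl (6R)-9-methyl-3-oxo-6-(prop-1-en-2-yl)-9-(triethylsilyloxy)decanoate F7.
- The dianion of F7, which can only form at C4, is acetylated with 14 to give 13.

Further compounds
F1 | step 9 | 3-iodo-2,4,6-trihydroxyacetophenone | CC(=O)c1c(O)cc(O)c(I)c1O
F2 | step 9 | 3-iodo-2,4,6-triacetoxyacetophenone | CC(=O)c1c(OC(C)=O)cc(OC(C)=O)c(I)c1OC(C)=O
F3 | step 9 | side-chain alkylzinc iodide, [5-methyl-2-(prop-1-en-2-yl)-5-(triethylsilyloxy)hexyl]zinc iodide with the configuration of 9 | C=C(C)[C@H](CCC(C)(C)O[Si](CC)(CC)CC)C[Zn]I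
F4 | step 9 | 3-[(2R)-5-methyl-2-(prop-1-en-2-yl)-5-(triethylsilyloxy)hexyl]-2,4,6-triacetoxyacetophenone | C=C(C)[C@H](CCC(C)(C)O[Si](CC)(CC)CC)Cc1c(OC(C)=O)cc(OC(C)=O)c(C(C)=O)c1OC(C)=O
F5 | step 8 | 4-hydroxy-6-methyl-5-[(2R)-5-methyl-2-(prop-1-en-2-yl)-5-(triethylsilyloxy)hexyl]-2H-pyran-2-one | C=C(C)[C@H](CCC(C)(C)O[Si](CC)(CC)CC)Cc1c(O)cc(=O)oc1C
F6 | step 8 | 4-hydroxy-5-[(2R)-5-methyl-2-(prop-1-en-2-yl)-5-(triethylsilyloxy)hexyl]-6-(2-oxopropyl)-2H-pyran-2-one | C=C(C)[C@H](CCC(C)(C)O[Si](CC)(CC)CC)Cc1c(O)cc(=O)oc1CC(C)=O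
F7 | step 6 | methyl (6R)-9-methyl-3-oxo-6-(prop-1-en-2-yl)-9-(triethylsilyloxy)decanoate | C=C(C)[C@H](CCC(C)(C)O[Si](CC)(CC)CC)CCC(=O)CC(=O)OC
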